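The ent-labdane core is unfolded to an acyclic (6E,10E)-geranyllinalool chain that already carries the C2 oxygen. One hydrogen-atom-transfer event at a terminal isopropenyl group creates the C4 centre, which closes ring A (C4–C5) and ring B (C9–C10) and ends as the C7=C8 alkene, so that C5, C9 and C10 are set from the C2 stereocentre alone. The step exploits the C4 gem-dimethyl group, the C10 methyl, the ring B C7=C8 alkene and the 1,3 relation between the C2 oxygen and C4. The precursor, a bis-silyl ether of the tetraenediol, is joined from (S)-linalool and (R)-epichlorohydrin through an allylic sulfone; desilylation and selective acylation follow.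

Key step: step 11

Remarks on the chemistry
- Structure check: the target is an ent-labdane, (2R,5R,9R,10R,13S) in labdane numbering, with the C2 oxygen equatorial and trans to the C10 methyl. The open-chain precursor is (3S,6E,10E,13R); chain C13 becomes ring C2 and chain C3 becomes C13. The descriptors agree with (S)-linalool and (R)-epichlorohydrin as sources.
- Numbering: labdane numbering is used for ring atoms, chain numbering (C1–C16) for open-chain compounds.
- Assumption: (S)-linalool of high enantiomeric purity is used, since its stereocentre is carried unchanged to C13.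
- Protecting groups: the tertiary C13 oxygen carries triethylsilyl (easy to put on a tertiary carbinol and to remove with fluoride), the secondary C2 oxygen carries tert-butyldimethylsilyl (robust, and the equatorial control group in ring A).

Step 1
Reactants: 1 (S)-linalool
Product: 2 (3S)-3,7-dimethyl-3-(triethylsilyloxy)octa-1,6-diene
Conditions: Et3SiOTf, 2,6-lutidine, CH2Cl2, −78 → 0 °C
Reagents that add atoms: triethylsilyl trifluoromethanesulfonate, CC[Si](CC)(CC)OS(=O)(=O)C(F)(F)F
Why: Silyl ether formation with the silyl triflate is the reliable way to cap a hindered tertiary allylic alcohol, and the stereocentre is not touched.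

Step 2
Reactants: 2 (3S)-3,7-dimethyl-3-(triethylsilyloxy)octa-1,6-diene
Product: 4 (2E,6S)-2,6-dimethyl-6-(triethylsilyloxy)octa-2,7-dien-1-ol, via enal 3 (not isolated)
Conditions: SeO2 (cat.), t-BuOOH, salicylic acid (cat.), CH2Cl2, rt; then NaBH4, MeOH, 0 °C
Reagents that add atoms: selenium dioxide (oxygen carrier), O=[Se]=O; tert-butyl hydroperoxide (terminal oxygen source), CC(C)(C)OO
Why: Selenium dioxide allylic oxidation (ene reaction, then [2,3]-sigmatropic shift) should select the (E)-methyl group of the trisubstituted alkene, the vinyl group has no allylic hydrogen, and borohydride returns the over-oxidised enal 3 to the alcohol.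

Step 3
Reactants: 4 (2E,6S)-2,6-dimethyl-6-(triethylsilyloxy)octa-2,7-dien-1-ol
Product: 5 (3S,6E)-8-bromo-3,7-dimethyl-3-(triethylsilyloxy)octa-1,6-diene
Conditions: CBr4, PPh3, CH2Cl2, −20 → 0 °C
Reagents that add atoms: carbon tetrabromide, BrC(Br)(Br)Br
Why: The Appel reaction is neutral, so the primary allylic alcohol should be replaced without allylic transposition and without ionising the tertiary allylic silyl ether.

Step 4
Reactants: 6 (R)-epichlorohydrin
Product: 7 (2R)-1-chloro-4-methylpent-4-en-2-ol
Conditions: CH2=C(CH3)MgBr, CuI (cat.), THF, −40 °C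
Reagents that add atoms: isopropenylmagnesium bromide, C=C(C)[Mg]Br
Why: Copper-catalysed Grignard opening attacks the unsubstituted epoxide carbon faster than it displaces chloride, so the C–O stereocentre of 6 is carried over unchanged.

Step 5
Reactants: 7 (2R)-1-chloro-4-methylpent-4-en-2-ol
Product: 9 (4R)-2-methylhept-1-en-6-yn-4-ol, via epoxide 8 (not isolated)
Conditions: LiC≡CH·H2N(CH2)2NH2 (3 equiv), DMSO, 0 °C → rt
Reagents that add atoms: lithium acetylide–ethylenediamine complex, [Li]C#C.NCCN
Why: The first equivalent of acetylide forms the alkoxide, which closes to epoxide 8 (intramolecular Williamson reaction), and the second opens 8 at its CH2 group (SN2), the stereocentre being a spectator in both events.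

Step 6
Reactants: 9 (4R)-2-methylhept-1-en-6-yn-4-ol
Product: 10 (4R)-4-(tert-butyldimethylsilyloxy)-2-methylhept-1-en-6-yne
Conditions: TBSCl, imidazole, DMF, rt
Reagents that add atoms: tert-butyldimethylsilyl chloride, CC(C)(C)[Si](C)(C)Cl
Why: Standard silylation of a secondary alcohol gives an ether that should withstand Me3Al, n-BuLi and LiEt3BH.

Step 7
Reactants: 10 (4R)-4-(tert-butyldimethylsilyloxy)-2-methylhept-1-en-6-yne
Product: 13 (2E,5R)-5-(tert-butyldimethylsilyloxy)-3,7-dimethylocta-2,7-dien-1-ol, via alkenylalane 11 (not isolated), via lithium aluminate 12 (not isolated)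
Conditions: Me3Al, Cp2ZrCl2 (cat.), CH2Cl2, 0 °C → rt; then n-BuLi, THF, −78 °C; (CH2O)n, −78 °C → rt
Reagents that add atoms: trimethylaluminium, C[Al](C)C; paraformaldehyde (as formaldehyde), C=O
Why: Negishi carboalumination adds methyl and aluminium syn across the terminal alkyne (methyl to the internal carbon), the 1,1-disubstituted alkene is inert, and the aluminate is hydroxymethylated with retention, which fixes the (E)-trisubstituted alkene.

Step 8
Reactants: 13 (2E,5R)-5-(tert-butyldimethylsilyloxy)-3,7-dimethylocta-2,7-dien-1-ol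
Product: 16 (4R,6E)-4-(tert-butyldimethylsilyloxy)-2,6-dimethyl-8-(phenylsulfonyl)octa-1,6-diene, via allylic mesylate 14 (not isolated), via allylic bromide 15 (not isolated)
Conditions: MsCl, Et3N, THF, −40 °C; LiBr, −40 → 0 °C; then PhSO2Na, DMF, rt
Reagents that add atoms: sodium benzenesulfinate, [Na+].[O-]S(=O)c1ccccc1
Why: Mesylation, bromide exchange and S-alkylation of the sulfinate are SN2 events at the primary allylic carbon, so alkene position and geometry should be kept.

Step 9
Reactants: 16 (4R,6E)-4-(tert-butyldimethylsilyloxy)-2,6-dimethyl-8-(phenylsulfonyl)octa-1,6-diene; 5 (3S,6E)-8-bromo-3,7-dimethyl-3-(triethylsilyloxy)octa-1,6-diene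
Product: 18 (3S,6E,10E,13R)-13-(tert-butyldimethylsilyloxy)-3,7,11,15-tetramethyl-9-(phenylsulfonyl)-3-(triethylsilyloxy)hexadeca-1,6,10,15-tetraene (both C9 epimers), via lithiated sulfone 17 (not isolated)
Conditions: n-BuLi, THF, −78 °C; then 5, −78 → −20 °C
Reagents that add atoms: none
Why: Sulfone alkylation: the α-sulfonyl allyllithium should react at its α-carbon with the primary allylic bromide by SN2, forming the chain C8–C9 bond with both alkene geometries untouched; the new sulfone-bearing centre is removed in step 10.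

Step 10
Reactants: 18 (3S,6E,10E,13R)-13-(tert-butyldimethylsilyloxy)-3,7,11,15-tetramethyl-9-(phenylsulfonyl)-3-(triethylsilyloxy)hexadeca-1,6,10,15-tetraene
Product: 19 (3S,6E,10E,13R)-13-(tert-butyldimethylsilyloxy)-3,7,11,15-tetramethyl-3-(triethylsilyloxy)hexadeca-1,6,10,15-tetraene
Conditions: Pd(dppp)Cl2 (cat.), LiEt3BH, THF, 0 °C
Reagents that add atoms: none
Why: Palladium-catalysed reductive desulfonylation of an allylic sulfone: hydride should attack the π-allyl complex at its less substituted end (chain C9), which keeps the C10=C11 alkene in place and (E), while silyl ethers and isolated alkenes are inert.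

Step 11
Reactants: 19 (3S,6E,10E,13R)-13-(tert-butyldimethylsilyloxy)-3,7,11,15-tetramethyl-3-(triethylsilyloxy)hexadeca-1,6,10,15-tetraene
Product: 20 tert-butyl{[(2R,4aR,8R,8aR)-4,4,7,8a-tetramethyl-8-[(3S)-3-methyl-3-(triethylsilyloxy)pent-4-en-1-yl]-1,2,3,4,4a,5,8,8a-octahydronaphthalen-2-yl]oxy}dimethylsilane (labdane numbering: 2-O-TBS, 13-O-TES ether of (2R,5R,9R,10R,13S)-labda-7,14-diene-2,13-diol)
Conditions: Co(salen)Cl (5 mol %, trivalent cobalt; salen = N,N′-bis(3,5-di-tert-butylsalicylidene)-1,2-cyclohexanediamine dianion), PhSiH3 (slow addition), N-fluoro-2,4,6-trimethylpyridinium triflate, 2,6-di-tert-butylpyridine, CH2Cl2/(CF3)2CHOH, 0 °C → rt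
Reagents that add atoms: none
Why: The cobalt hydride formed from Co(salen)Cl and PhSiH3 should hand a hydrogen atom to the CH2 terminus of the isopropenyl group (a future C4 methyl), and the tertiary C4 radical, or the C4 cation reached from it by oxidation through an alkylcobalt species, attacks C5, the new C10 centre attacks C9, and the C8 centre is oxidised and loses H7 to the 2,4,6-trimethylpyridine released from the oxidant. The closest known reaction type is the cobalt–salen hydrogen-atom-transfer radical–polar crossover cyclization of polyenes, ended here by alkene formation as in hydrogen-atom-transfer cycloisomerization. Ring A closes 6-endo through C4–C5 and ring B closes 6-endo through C9–C10, each in a chair. C5 and C10 follow from anti addition across the (E)-C5=C10 alkene (trans ring fusion) and C9 from the (E)-C8=C9 alkene (side chain equatorial, cis to the C10 methyl); the absolute sense is fixed by the (R)-C2 silyloxy group, which should sit equatorial because an axial one would be 1,3-diaxial to both the C10 methyl and the axial C4 methyl. The step needs initiation at the isopropenyl group only and proton loss towards C7: the first rests on the 1,1-disubstituted alkene being the best hydrogen-atom acceptor (the vinyl group is monosubstituted and screened by the silyloxy-bearing C13), the second on an exocyclic C8=C17 isomer being itself a 1,1-disubstituted alkene that re-enters the cycle and should drain to the less reactive C7=C8 alkene. Neutral initiation leaves the acid-labile tertiary allylic silyl ether at C13 alone, and the C2 oxygen, 1,3 to C4, cannot be expelled from the C4 intermediate.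

Step 12
Reactants: 20 the bis-silyl ether from step 11
Product: 21 (2R,4aR,8R,8aR)-8-[(3S)-3-hydroxy-3-methylpent-4-en-1-yl]-4,4,7,8a-tetramethyl-1,2,3,4,4a,5,8,8a-octahydronaphthalen-2-ol
Conditions: Bu4NF, THF, rt → 50 °C
Reagents that add atoms: none
Why: Fluoride-induced desilylation should cleave the tertiary triethylsilyl ether at room temperature and the secondary tert-butyldimethylsilyl ether on gentle warming, and the basic medium does not ionise the tertiary allylic alcohol.

Step 13
Reactants: 21 the diol from step 12; 22 3-methylbut-2-enoic acid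
Product: 23 (2R,4aR,8R,8aR)-8-[(3S)-3-hydroxy-3-methylpent-4-en-1-yl]-4,4,7,8a-tetramethyl-1,2,3,4,4a,5,8,8a-octahydronaphthalen-2-yl 3-methylbut-2-enoate (CNP0252389.1)
Conditions: DCC, DMAP (cat.), CH2Cl2, 0 °C → rt
Reagents that add atoms: none
Why: Steglich esterification should acylate the unhindered equatorial secondary C2 hydroxyl with retention, whereas the tertiary allylic C13 hydroxyl does not react with the acylpyridinium species under these conditions.

Compound list
1 | (S)-linalool, (3S)-3,7-dimethylocta-1,6-dien-3-ol | C=C[C@@](C)(O)CCC=C(C)C | starting material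
2 | (3S)-3,7-dimethyl-3-(triethylsilyloxy)octa-1,6-diene | C=C[C@@](C)(O[Si](CC)(CC)CC)CCC=C(C)C | intermediate
3 | (2E,6S)-2,6-dimethyl-6-(triethylsilyloxy)octa-2,7-dienal (not isolated) | C=C[C@@](C)(O[Si](CC)(CC)CC)CC/C=C(\C)C=O | intermediate
4 | (2E,6S)-2,6-dimethyl-6-(triethylsilyloxy)octa-2,7-dien-1-ol | C=C[C@@](C)(O[Si](CC)(CC)CC)CC/C=C(\C)CO | intermediate
5 | (3S,6E)-8-bromo-3,7-dimethyl-3-(triethylsilyloxy)octa-1,6-diene | C=C[C@@](C)(O[Si](CC)(CC)CC)CC/C=C(\C)CBr | intermediate
6 | (R)-epichlorohydrin, (2R)-2-(chloromethyl)oxirane | ClC[C@H]1CO1 | starting material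
7 | (2R)-1-chloro-4-methylpent-4-en-2-ol | ClC[C@H](O)CC(C)=C | intermediate
8 | (2R)-2-(2-methylprop-2-en-1-yl)oxirane (not isolated) | C=C(C)C[C@@H]1CO1 | intermediate
9 | (4R)-2-methylhept-1-en-6-yn-4-ol | C#CC[C@H](O)CC(C)=C | intermediate
10 | (4R)-4-(tert-butyldimethylsilyloxy)-2-methylhept-1-en-6-yne | C#CC[C@H](O[Si](C)(C)C(C)(C)C)CC(C)=C | intermediate
11 | [(1E,4R)-4-(tert-butyldimethylsilyloxy)-2,6-dimethylhepta-1,6-dien-1-yl]dimethylalane (not isolated) | C[Al](C)/C=C(\C)C[C@H](O[Si](C)(C)C(C)(C)C)CC(C)=C | intermediate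
12 | lithium butyl[(1E,4R)-4-(tert-butyldimethylsilyloxy)-2,6-dimethylhepta-1,6-dien-1-yl]dimethylaluminate (not isolated) | [Li+].CCCC[Al-](C)(C)/C=C(\C)C[C@H](O[Si](C)(C)C(C)(C)C)CC(C)=C | intermediate
13 | (2E,5R)-5-(tert-butyldimethylsilyloxy)-3,7-dimethylocta-2,7-dien-1-ol | OC/C=C(\C)C[C@H](O[Si](C)(C)C(C)(C)C)CC(C)=C | intermediate
14 | (2E,5R)-5-(tert-butyldimethylsilyloxy)-3,7-dimethylocta-2,7-dien-1-yl methanesulfonate (not isolated) | CS(=O)(=O)OC/C=C(\C)C[C@H](O[Si](C)(C)C(C)(C)C)CC(C)=C | intermediate
15 | (4R,6E)-8-bromo-4-(tert-butyldimethylsilyloxy)-2,6-dimethylocta-1,6-diene (not isolated) | BrC/C=C(\C)C[C@H](O[Si](C)(C)C(C)(C)C)CC(C)=C | intermediate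
16 | (4R,6E)-4-(tert-butyldimethylsilyloxy)-2,6-dimethyl-8-(phenylsulfonyl)octa-1,6-diene | O=S(=O)(C/C=C(\C)C[C@H](O[Si](C)(C)C(C)(C)C)CC(C)=C)c1ccccc1 | intermediate
17 | α-lithio derivative of sulfone 16 (not isolated) | [Li]C(/C=C(\C)C[C@H](O[Si](C)(C)C(C)(C)C)CC(C)=C)S(=O)(=O)c1ccccc1 | intermediate
18 | (3S,6E,10E,13R)-13-(tert-butyldimethylsilyloxy)-3,7,11,15-tetramethyl-9-(phenylsulfonyl)-3-(triethylsilyloxy)hexadeca-1,6,10,15-tetraene (both C9 epimers) | C=C[C@@](C)(O[Si](CC)(CC)CC)CC/C=C(\C)CC(/C=C(\C)C[C@H](O[Si](C)(C)C(C)(C)C)CC(C)=C)S(=O)(=O)c1ccccc1 | intermediate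
19 | (3S,6E,10E,13R)-13-(tert-butyldimethylsilyloxy)-3,7,11,15-tetramethyl-3-(triethylsilyloxy)hexadeca-1,6,10,15-tetraene (key-step precursor) | C=C[C@@](C)(O[Si](CC)(CC)CC)CC/C=C(\C)CC/C=C(\C)C[C@H](O[Si](C)(C)C(C)(C)C)CC(C)=C | intermediate
20 | tert-butyl{[(2R,4aR,8R,8aR)-4,4,7,8a-tetramethyl-8-[(3S)-3-methyl-3-(triethylsilyloxy)pent-4-en-1-yl]-1,2,3,4,4a,5,8,8a-octahydronaphthalen-2-yl]oxy}dimethylsilane (key-step product) | C=C[C@@](C)(O[Si](CC)(CC)CC)CC[C@@H]1C(C)=CC[C@@H]2C(C)(C)C[C@@H](O[Si](C)(C)C(C)(C)C)C[C@@]12C | intermediate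
21 | (2R,4aR,8R,8aR)-8-[(3S)-3-hydroxy-3-methylpent-4-en-1-yl]-4,4,7,8a-tetramethyl-1,2,3,4,4a,5,8,8a-octahydronaphthalen-2-ol | C=C[C@@](C)(O)CC[C@@H]1C(C)=CC[C@@H]2C(C)(C)C[C@@H](O)C[C@@]12C | intermediate
22 | 3-methylbut-2-enoic acid | CC(C)=CC(=O)O | starting material
23 | (2R,4aR,8R,8aR)-8-[(3S)-3-hydroxy-3-methylpent-4-en-1-yl]-4,4,7,8a-tetramethyl-1,2,3,4,4a,5,8,8a-octahydronaphthalen-2-yl 3-methylbut-2-enoate | C=C[C@@](C)(O)CC[C@@H]1C(C)=CC[C@@H]2C(C)(C)C[C@@H](OC(=O)C=C(C)C)C[C@@]12C | target

Total step count: 13. Longest linear sequence: 10 steps (steps 4 to 13, from 6).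

Steps most likely to fail

Step 11. The cascade may go astray in several ways:
- hydrogen-atom transfer to the vinyl group;
- a stop after ring A;
- proton loss from C17 or C9 instead of C7;
- capture of the C8 cation by fluoride or by the C13 silyloxy oxygen (tetrahydropyran formation).

The fallback replaces the cationic ending by a radical fragmentation that can only give the C7=C8 alkene. It sets out from 5 and 13 and comes back at 20. Bromide 5 and PhSO2Na in DMF should give (3S,6E)-3,7-dimethyl-8-(phenylsulfonyl)-3-(triethylsilyloxy)octa-1,6-diene F1. Alcohol 13 is taken to bromide 15 as in step 8, this time isolated. n-BuLi converts F1 into the α-lithio derivative of sulfone F1 F2. Alkylation of F2 with 15 should give (3S,6E,10E,13R)-13-(tert-butyldimethylsilyloxy)-3,7,11,15-tetramethyl-8-(phenylsulfonyl)-3-(triethylsilyloxy)hexadeca-1,6,10,15-tetraene F3, with the sulfonyl group on the future C7. Under purely radical hydrogen-atom-transfer conditions (Fe(acac)3, trivalent iron, PhSiH3, EtOH, 60 °C) the C4 radical should close both rings. The C8 radical then expels the benzenesulfonyl radical from C7, the addition–fragmentation known for allyl sulfones, to give 20. No oxidant and no cation are involved, so neither misdirected proton loss nor capture by fluoride or oxygen can occur.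

Step 7. Carbometalation next to the silyloxy-bearing carbon may be slow and accompanied by desilylation, and capture of the aluminate by formaldehyde may be incomplete. The fallback builds the trisubstituted alkene by directed hydroalumination, iodination and methylation of a propargylic alcohol. It sets out from 7 and comes back at 13.
- Chlorohydrin 7 is closed with KOH to epoxide 8, now isolated.
- BF3·OEt2-assisted opening of 8 with the lithium acetylide of 2-(prop-2-yn-1-yloxy)tetrahydro-2H-pyran should give (4R)-2-methyl-8-(tetrahydro-2H-pyran-2-yloxy)oct-1-en-6-yn-4-ol F4.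
- TBSCl and imidazole give tert-butyldimethyl{[(4R)-2-methyl-8-(tetrahydro-2H-pyran-2-yloxy)oct-1-en-6-yn-4-yl]oxy}silane F5.
- Pyridinium p-toluenesulfonate in MeOH frees (5R)-5-(tert-butyldimethylsilyloxy)-7-methyloct-7-en-2-yn-1-ol F6.
- NaAlH2(OCH2CH2OCH3)2 should add hydride and aluminium trans across the alkyne to give the cyclic sodium alkoxy(alkenyl)aluminate F7.
- I2 at −78 °C converts F7 into (2Z,5R)-5-(tert-butyldimethylsilyloxy)-3-iodo-7-methylocta-2,7-dien-1-ol F8.
- LiCuMe2 replaces iodine by methyl with retention to give 13.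

Step 10. Hydride may be delivered to the tertiary allyl terminus (alkene transposition), the π-allyl complex may equilibrate (E to Z leakage), or a palladium hydride may move the isolated alkenes. The fallback joins the two halves directly and needs no sulfone. It sets out from 13 and comes back at 19. MsCl, LiCl and 2,4,6-collidine in DMF should convert 13 into (4R,6E)-4-(tert-butyldimethylsilyloxy)-8-chloro-2,6-dimethylocta-1,6-diene F9. Activated barium (from BaI2 and lithium biphenylide, THF, −78 °C) turns F9 into [(2E,5R)-5-(tert-butyldimethylsilyloxy)-3,7-dimethylocta-2,7-dien-1-yl]barium chloride F10. F10 should couple with bromide 5 at its α-carbon with retention of alkene geometry to give 19.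

Further compounds
F1 | step 11 | (3S,6E)-3,7-dimethyl-8-(phenylsulfonyl)-3-(triethylsilyloxy)octa-1,6-diene | C=C[C@@](C)(O[Si](CC)(CC)CC)CC/C=C(\C)CS(=O)(=O)c1ccccc1
F2 | step 11 | α-lithio derivative of sulfone F1 | C=C[C@@](C)(O[Si](CC)(CC)CC)CC/C=C(\C)C([Li])S(=O)(=O)c1ccccc1
F3 | step 11 | (3S,6E,10E,13R)-13-(tert-butyldimethylsilyloxy)-3,7,11,15-tetramethyl-8-(phenylsulfonyl)-3-(triethylsilyloxy)hexadeca-1,6,10,15-tetraene | C=C[C@@](C)(O[Si](CC)(CC)CC)CC/C=C(\C)C(C/C=C(\C)C[C@H](O[Si](C)(C)C(C)(C)C)CC(C)=C)S(=O)(=O)c1ccccc1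
F4 | step 7 | (4R)-2-methyl-8-(tetrahydro-2H-pyran-2-yloxy)oct-1-en-6-yn-4-ol | C=C(C)C[C@@H](O)CC#CCOC1CCCCO1
F5 | step 7 | tert-butyldimethyl{[(4R)-2-methyl-8-(tetrahydro-2H-pyran-2-yloxy)oct-1-en-6-yn-4-yl]oxy}silane | C=C(C)C[C@@H](O[Si](C)(C)C(C)(C)C)CC#CCOC1CCCCO1
F6 | step 7 | (5R)-5-(tert-butyldimethylsilyloxy)-7-methyloct-7-en-2-yn-1-ol | C=C(C)C[C@@H](O[Si](C)(C)C(C)(C)C)CC#CCO
F7 | step 7 | cyclic sodium alkoxy(alkenyl)bis(2-methoxyethoxy)aluminate from F6 | [Na+].COCCO[Al-]1(OCCOC)OCC=C1C[C@H](O[Si](C)(C)C(C)(C)C)CC(C)=C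
F8 | step 7 | (2Z,5R)-5-(tert-butyldimethylsilyloxy)-3-iodo-7-methylocta-2,7-dien-1-ol | OC/C=C(\I)C[C@H](O[Si](C)(C)C(C)(C)C)CC(C)=C
F9 | step 10 | (4R,6E)-4-(tert-butyldimethylsilyloxy)-8-chloro-2,6-dimethylocta-1,6-diene | ClC/C=C(\C)C[C@H](O[Si](C)(C)C(C)(C)C)CC(C)=C
F10 | step 10 | [(2E,5R)-5-(tert-butyldimethylsilyloxy)-3,7-dimethylocta-2,7-dien-1-yl]barium chloride | Cl[Ba]C/C=C(\C)C[C@H](O[Si](C)(C)C(C)(C)C)CC(C)=C
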